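**Assumption (one line):** the target has no stereocentre and no stereogenic double bond, so it is achiral and needs no stereocontrol; 4-(benzyloxy)-2-hydroxybenzoic acid is taken as a catalogue starting material.

## Retrosynthetic overview

1. Target ⇒ global hydrogenolysis of a depside that carries one benzyl ester (ring A) and one benzyl ether (ring B).
2. Key disconnection: the depside ester C–O bond, made by carbodiimide esterification of the ring B keto acid with the free 4-OH of the ring A benzyl ester.
3. Both partners come from one keto acid, 4-(benzyloxy)-2-hydroxy-6-(2-oxoheptyl)benzoic acid; debenzylation and carboxylate benzylation turn part of it into the ring A phenol.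
4. That keto acid ⇒ carboxylate-directed ortho C–H acylmethylation of 4-(benzyloxy)-2-hydroxybenzoic acid with a hexanoyl sulfoxonium ylide (from methyl hexanoate and trimethylsulfoxonium iodide).
5. No ring is formed: ring A and ring B are both bought in as the same salicylic acid; the order is side chain, then ester bond, then deprotection.

## Route

Step 1
Reactants: 1 methyl hexanoate; 2 trimethylsulfoxonium iodide
Product: 4 1-[dimethyl(oxo)-λ6-sulfanylidene]heptan-2-one, via dimethylsulfoxonium methylide 3 (not isolated)
Conditions: 2 (3.0 equiv), KOtBu (3.0 equiv), THF, reflux, 2 h; then 1 (1.0 equiv), reflux, 3 h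
Reagents that add atoms: none
Why: Corey–Chaykovsky-type acylation of the methylide: it adds to the ester, methoxide leaves and removes the acidic α-proton, and the ketone-stabilised ylide formed is too weak a nucleophile to add again.

Step 2
Reactants: 5 4-(benzyloxy)-2-hydroxybenzoic acid; 4 1-[dimethyl(oxo)-λ6-sulfanylidene]heptan-2-one
Product: 6 4-(benzyloxy)-2-hydroxy-6-(2-oxoheptyl)benzoic acid
Conditions: [Cp*Rh(MeCN)3](SbF6)2 (5 mol%; Cp* = pentamethylcyclopentadienyl), NaOAc (30 mol%), 4 (1.2 equiv), HFIP, 40 °C, 12 h; cold 1 M HCl work-up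
Reagents that add atoms: none
Why: Proposed new method: carboxylate-directed ortho C–H acylmethylation of an unprotected salicylic acid, stopped at the open keto acid. Acetate-assisted concerted metalation–deprotonation by the cationic trivalent rhodium centre at C6, the only free position ortho to the carboxylate, gives a five-membered rhodacycle; ylide 4 binds through carbon and loses DMSO to give a rhodium carbene; migratory insertion forms the aryl–CH(Rh)–C(=O)pentyl bond; protodemetalation by the substrate acid releases 6. The low temperature, the acetate buffer and the absence of silver salts or strong acid are chosen to keep the keto acid from lactonising, since such keto acids are isolable and cyclise only with hot acid or anhydrides. The closest known reaction type is the Cp*Rh-catalysed C–H acylmethylation/annulation of benzoic acids and N-methoxybenzamides with sulfoxonium ylides, which is run hot with acid additives and goes on to isocoumarins.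

Step 3
Reactants: 6 4-(benzyloxy)-2-hydroxy-6-(2-oxoheptyl)benzoic acid (half of the material)
Product: 7 2,4-dihydroxy-6-(2-oxoheptyl)benzoic acid
Conditions: H2 (1 atm), Pd/C (10 wt% Pd), EtOAc, rt, 2 h; filter, evaporate below 30 °C
Reagents that add atoms: none
Why: Heterogeneous hydrogenolysis of the aryl benzyl ether; the benzyl alkyl ketone, the acid and the arene are inert under 1 atm H2 at room temperature.

Step 4
Reactants: 7 2,4-dihydroxy-6-(2-oxoheptyl)benzoic acid
Product: 8 benzyl 2,4-dihydroxy-6-(2-oxoheptyl)benzoate
Conditions: BnBr (1.05 equiv), KHCO3 (1.1 equiv), DMF, rt, 12 h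
Reagents that add atoms: benzyl bromide, BrCc1ccccc1
Why: Chemoselective carboxylate O-alkylation (SN2): bicarbonate ionises only the carboxylic acid (pKa about 3) and leaves both phenols (pKa above 8) protonated, so only the ester forms.

Step 5
Reactants: 6 4-(benzyloxy)-2-hydroxy-6-(2-oxoheptyl)benzoic acid; 8 benzyl 2,4-dihydroxy-6-(2-oxoheptyl)benzoate
Product: 9 benzyl 4-{[4-(benzyloxy)-2-hydroxy-6-(2-oxoheptyl)benzoyl]oxy}-2-hydroxy-6-(2-oxoheptyl)benzoate
Conditions: DCC (1.1 equiv), toluene/Et2O, 0 °C to rt, 16 h, no amine base
Reagents that add atoms: none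
Why: Carbodiimide (Steglich-type) esterification: the O-acylisourea of 6 is attacked by the 4-OH of 8, the only phenol in either partner not locked in a hydrogen bond to an ortho carbonyl, and the cold, base-free medium disfavours enol-lactonisation of the activated keto acid.

Step 6
Reactants: 9 benzyl 4-{[4-(benzyloxy)-2-hydroxy-6-(2-oxoheptyl)benzoyl]oxy}-2-hydroxy-6-(2-oxoheptyl)benzoate
Product: 10 4-{[2,4-dihydroxy-6-(2-oxoheptyl)benzoyl]oxy}-2-hydroxy-6-(2-oxoheptyl)benzoic acid
Conditions: H2 (1 atm), Pd/C (10 wt% Pd), EtOAc, rt, 1–2 h; filter, evaporate below 30 °C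
Reagents that add atoms: none
Why: Global hydrogenolysis of the benzyl ester and the benzyl ether under neutral conditions, which the acid- and base-sensitive aryl ester and both ketones tolerate.

## Compound list

1 | methyl hexanoate | CCCCCC(=O)OC | starting material
2 | trimethylsulfoxonium iodide | C[S+](C)(C)=O.[I-] | starting material
3 | dimethylsulfoxonium methylide | C=S(C)(C)=O | intermediate
4 | 1-[dimethyl(oxo)-λ6-sulfanylidene]heptan-2-one (hexanoyl-stabilised sulfoxonium ylide) | CCCCCC(=O)C=S(C)(C)=O | intermediate
5 | 4-(benzyloxy)-2-hydroxybenzoic acid | O=C(O)c1ccc(OCc2ccccc2)cc1O | starting material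
6 | 4-(benzyloxy)-2-hydroxy-6-(2-oxoheptyl)benzoic acid | CCCCCC(=O)Cc1cc(OCc2ccccc2)cc(O)c1C(=O)O | intermediate
7 | 2,4-dihydroxy-6-(2-oxoheptyl)benzoic acid | CCCCCC(=O)Cc1cc(O)cc(O)c1C(=O)O | intermediate
8 | benzyl 2,4-dihydroxy-6-(2-oxoheptyl)benzoate | CCCCCC(=O)Cc1cc(O)cc(O)c1C(=O)OCc1ccccc1 | intermediate
9 | benzyl 4-{[4-(benzyloxy)-2-hydroxy-6-(2-oxoheptyl)benzoyl]oxy}-2-hydroxy-6-(2-oxoheptyl)benzoate | CCCCCC(=O)Cc1cc(OC(=O)c2c(O)cc(OCc3ccccc3)cc2CC(=O)CCCCC)cc(O)c1C(=O)OCc1ccccc1 | intermediate
10 | 4-{[2,4-dihydroxy-6-(2-oxoheptyl)benzoyl]oxy}-2-hydroxy-6-(2-oxoheptyl)benzoic acid | CCCCCC(=O)Cc1cc(OC(=O)c2c(O)cc(O)cc2CC(=O)CCCCC)cc(O)c1C(=O)O | target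

## Step count and risks

Total steps: 6. Longest linear sequence: 6 (steps 1 to 6, because the ring A partner 8 is made from 6).

The three steps most likely to fail, with fallbacks:

Step 2 (the proposed new C–H acylmethylation). The risks are lactonisation to the isocoumarin, O-alkylation of the acid by the ylide, and catalyst inhibition by the salicylate. The fallback uses known chemistry, sets out from 5 and 4 and comes back at 6. The same two partners are put through the established annulative coupling ([Cp*RhCl2]2, AgSbF6, HFIP, 100 °C), where acylmethylation is followed by cyclodehydration, to give 6-(benzyloxy)-8-hydroxy-3-pentyl-1H-isochromen-1-one F1. The enol lactone is then opened with aqueous KOH in THF at rt and the solution acidified cold with HCl, the classical isocoumarin-to-keto-acid hydrolysis, to give 6.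

Step 4 (mono-benzylation of the tri-acidic keto acid 7). The risks are phenol O-alkylation at O-4 and base-induced side reactions of the keto acid. The fallback sets out from 7 and comes back at 10, with a different ester group and no base. 7 is treated with diphenyldiazomethane in acetone at rt, which only the carboxylic acid can protonate, to give diphenylmethyl 2,4-dihydroxy-6-(2-oxoheptyl)benzoate F2. F2 is coupled with 6 (DCC, as in step 5) to give diphenylmethyl 4-{[4-(benzyloxy)-2-hydroxy-6-(2-oxoheptyl)benzoyl]oxy}-2-hydroxy-6-(2-oxoheptyl)benzoate F3. Hydrogenolysis (H2, Pd/C, EtOAc) cleaves the diphenylmethyl ester and the benzyl ether together to give 10.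

Step 5 (esterification with a donor acid that carries a free ketone). The risk is that the activated acid of 6 enol-lactonises to the isocoumarin, or reacts sluggishly because it is 2,6-disubstituted. The fallback sets out from 8 and comes back at 9, and reverses the polarity of the C–O bond formation so that the acid of 6 is never activated. 8 is triflated selectively at the non-chelated 4-OH (PhNTf2, Et3N, CH2Cl2) to give benzyl 2-hydroxy-6-(2-oxoheptyl)-4-{[(trifluoromethyl)sulfonyl]oxy}benzoate F4. The carboxylate of 6 is then joined to F4 by nickel/photoredox carboxylate O-arylation (NiBr2(dme), 4,4'-di-tert-butyl-2,2'-bipyridine, Ir(ppy)3, amine base, DMF, blue LEDs), giving 9. This coupling is established for aryl bromides; its use with the aryl triflate is assumed, not demonstrated.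

## Further compounds

F1 | step 2 | 6-(benzyloxy)-8-hydroxy-3-pentyl-1H-isochromen-1-one | CCCCCC1=Cc2cc(OCc3ccccc3)cc(O)c2C(=O)O1
F2 | step 4 | diphenylmethyl 2,4-dihydroxy-6-(2-oxoheptyl)benzoate | CCCCCC(=O)Cc1cc(O)cc(O)c1C(=O)OC(c1ccccc1)c1ccccc1
F3 | step 4 | diphenylmethyl 4-{[4-(benzyloxy)-2-hydroxy-6-(2-oxoheptyl)benzoyl]oxy}-2-hydroxy-6-(2-oxoheptyl)benzoate | CCCCCC(=O)Cc1cc(OC(=O)c2c(O)cc(OCc3ccccc3)cc2CC(=O)CCCCC)cc(O)c1C(=O)OC(c1ccccc1)c1ccccc1
F4 | step 5 | benzyl 2-hydroxy-6-(2-oxoheptyl)-4-{[(trifluoromethyl)sulfonyl]oxy}benzoate | CCCCCC(=O)Cc1cc(OS(=O)(=O)C(F)(F)F)cc(O)c1C(=O)OCc1ccccc1
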